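The ten-membered ring (C1 angeloyloxy carbon, C2, C3–C4 epoxide, C5 acetoxy carbon, C6 isopropyl carbon, C7, C8, C9–C10 epoxide) contains the 1,5-diene array C7=C6–C5(O)–C10–C9=C8 of a six-membered ring C5–C4–C3–C2–C1–C10. An anionic oxy-Cope rearrangement of cyclohexenol 15, which carries a 3-methylbut-1-en-2-yl group on the carbinol carbon C5 and a trans isopropenyl group on C10, therefore forms the C7–C8 bond, cleaves C5–C10 and delivers the cyclodecadienone in one operation; its chair transition state fixes the C9=C10 geometry and passes the single aldol-derived stereocenter (C1) on to C6. Enone inversion, reduction and one double epoxidation then set C5, C3, C4, C9 and C10 by substrate control.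

Key step: step 9

Remarks on the chemistry: 2-bromo-3-methylbut-1-ene (12) is taken as purchasable. The atom labels C1–C10 defined above are used for every intermediate. Compound 19 is expected as a mixture of epimers at the tin-bearing carbon C3, which is of no consequence because C3 becomes sp2 again in step 11.

**Step 1**
Reactants: 1 (S)-4-benzyloxazolidin-2-one; 2 3-methylbut-2-enoyl chloride
Product: 3 (S)-4-benzyl-3-(3-methylbut-2-enoyl)oxazolidin-2-one
Conditions: n-BuLi, THF, −78 °C; then 2, −78 → 0 °C
Reagents that add atoms: none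
Why: N-acylation of the lithiated oxazolidinone by the acid chloride (standard imide formation); no stereocenter is touched.

**Step 2**
Reactants: 4 3-methylbut-3-en-1-ol
Product: 5 3-methylbut-3-enal
Conditions: Dess–Martin periodinane, NaHCO3, CH2Cl2, 0 → 25 °C; filtered cold solution used at once
Reagents that add atoms: none
Why: Dess–Martin oxidation of a primary alcohol under buffered, non-basic conditions should stop at the β,γ-unsaturated aldehyde, which is used immediately before it can move into conjugation.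

**Step 3**
Reactants: 3 (S)-4-benzyl-3-(3-methylbut-2-enoyl)oxazolidin-2-one; 5 3-methylbut-3-enal
Product: 7 (S)-4-benzyl-3-[(2S,3R)-3-hydroxy-5-methyl-2-(prop-1-en-2-yl)hex-5-enoyl]oxazolidin-2-one, via boron dienolate 6 (not isolated)
Conditions: Bu2BOTf, Et3N, CH2Cl2, −78 → 0 °C; then 5, −78 → 0 °C; pH 7 buffer, MeOH, H2O2, 0 °C
Reagents that add atoms: none
Why: γ-Deprotonation of the boron-complexed imide gives the (Z)-dienolate 6, which reacts at its α-carbon through a Zimmerman–Traxler chair (Evans syn-aldol, deconjugative variant), the (S)-benzyl auxiliary setting C1 (3R) and the temporary C10 center (2S).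

**Step 4**
Reactants: 7 (S)-4-benzyl-3-[(2S,3R)-3-hydroxy-5-methyl-2-(prop-1-en-2-yl)hex-5-enoyl]oxazolidin-2-one
Product: 8 (2S,3R)-3-hydroxy-N-methoxy-N,5-dimethyl-2-(prop-1-en-2-yl)hex-5-enamide
Conditions: MeNH(OMe)·HCl, AlMe3, THF, −20 → 0 °C
Reagents that add atoms: N,O-dimethylhydroxylamine hydrochloride, CNOC.Cl
Why: AlMe3-mediated transamination of a β-hydroxy N-acyloxazolidinone to the Weinreb amide, assisted by the aluminium alkoxide, should release the auxiliary without epimerisation at C10.

**Step 5**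
Reactants: 8 (2S,3R)-3-hydroxy-N-methoxy-N,5-dimethyl-2-(prop-1-en-2-yl)hex-5-enamide
Product: 9 (2S,3R)-3-[(tert-butyldimethylsilyl)oxy]-N-methoxy-N,5-dimethyl-2-(prop-1-en-2-yl)hex-5-enamide
Conditions: TBSOTf, 2,6-lutidine, CH2Cl2, −78 → 0 °C
Reagents that add atoms: tert-butyldimethylsilyl trifluoromethanesulfonate, CC(C)(C)[Si](C)(C)OS(=O)(=O)C(F)(F)F
Why: Silylation of the secondary alcohol with a silyl triflate and a hindered base; the ether blocks retro-aldol cleavage and β-elimination in the organometallic steps that follow.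

**Step 6**
Reactants: 9 (2S,3R)-3-[(tert-butyldimethylsilyl)oxy]-N-methoxy-N,5-dimethyl-2-(prop-1-en-2-yl)hex-5-enamide
Product: 10 (4S,5R)-5-[(tert-butyldimethylsilyl)oxy]-7-methyl-4-(prop-1-en-2-yl)octa-1,7-dien-3-one
Conditions: CH2=CHMgBr, THF, −78 → 0 °C; poured into cold aq. HCl
Reagents that add atoms: vinylmagnesium bromide, C=C[Mg]Br
Why: Grignard addition to a Weinreb amide stops at the chelated tetrahedral intermediate and should give the vinyl ketone on acidic quench, which also keeps the released amine from adding to the enone.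

**Step 7**
Reactants: 10 (4S,5R)-5-[(tert-butyldimethylsilyl)oxy]-7-methyl-4-(prop-1-en-2-yl)octa-1,7-dien-3-one
Product: 11 (5R,6S)-5-[(tert-butyldimethylsilyl)oxy]-3-methyl-6-(prop-1-en-2-yl)cyclohex-2-en-1-one
Conditions: second-generation Hoveyda–Grubbs catalyst RuCl2(H2IMes)(=CH-C6H4-2-O-i-Pr) (5 mol %), toluene, 80 °C
Reagents that add atoms: none
Why: Ring-closing metathesis between the vinyl ketone and the methallyl group closes the six-membered trisubstituted enone (the isopropenyl group could only give a cyclobutene) under neutral conditions that spare the α-center and the silyl ether.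

**Step 8**
Reactants: 11 (5R,6S)-5-[(tert-butyldimethylsilyl)oxy]-3-methyl-6-(prop-1-en-2-yl)cyclohex-2-en-1-one; 12 2-bromo-3-methylbut-1-ene
Product: 15 (1R,5R,6S)-5-[(tert-butyldimethylsilyl)oxy]-3-methyl-1-(3-methylbut-1-en-2-yl)-6-(prop-1-en-2-yl)cyclohex-2-en-1-ol, via vinyllithium reagent 13 (not isolated), via organocerium reagent 14 (not isolated)
Conditions: 12, t-BuLi (2 equiv), THF, −78 °C; CeCl3 (dried), −78 °C; then 11, −78 °C; aq. NH4Cl
Reagents that add atoms: none
Why: 1,2-Addition of the weakly basic organocerium reagent to the enone carbonyl from the equatorial direction, trans to the neighbouring equatorial isopropenyl group, should set the carbinol center C5 with the two alkenyl groups trans and without enolisation of the β-silyloxy ketone.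

**Step 9**
Reactants: 15 (1R,5R,6S)-5-[(tert-butyldimethylsilyl)oxy]-3-methyl-1-(3-methylbut-1-en-2-yl)-6-(prop-1-en-2-yl)cyclohex-2-en-1-ol
Product: 18 (2Z,5R,6E,10S)-5-[(tert-butyldimethylsilyl)oxy]-3,7-dimethyl-10-(propan-2-yl)cyclodeca-2,6-dien-1-one, via potassium alkoxide 16 (not isolated), via potassium enolate 17 (not isolated)
Conditions: KH, 18-crown-6, THF, 0 → 25 °C; then poured into AcOH/THF at −78 °C
Reagents that add atoms: none
Why: Deprotonation gives alkoxide 16, in which the C5–C10 bond is weakened so that a concerted [3,3]-sigmatropic shift through the 1,5-diene C7=C6–C5–C10–C9=C8 forms C7–C8 and cleaves C5–C10 (anionic oxy-Cope rearrangement, the type known for 1,2-dialkenylcyclohexenols giving cyclodecadienones). The ten-membered ring is closed as a four-carbon ring expansion of the cyclohexene through a chair transition state in which both alkenyl groups and the C1 silyloxy group are equatorial. This geometry makes C9=C10 (E), leaves the former ring alkene C3=C4 (Z), and gives enolate 17 with C4 and C7 trans across C5=C6, a planar-chiral unit that cannot turn inside the ring because neither its oxygen nor its isopropyl group can pass through. C6, the only new stereocenter, is set when the cold acid quench protonates the enolate on its outer face (the inner face is covered by the C9=C10 bond), so the C1 center is relayed to C6 with the C1 oxygen and the C6 isopropyl group on the same ring face. The step needs the chair rather than the boat pathway and must avoid silyl migration and β-fragmentation: the trans-diequatorial alkenyl groups secure the first, and the trans 1,3-relationship of the C5 alkoxide to the C1 silyl ether, a poor leaving group, secures the second.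

**Step 10**
Reactants: 18 (2Z,5R,6E,10S)-5-[(tert-butyldimethylsilyl)oxy]-3,7-dimethyl-10-(propan-2-yl)cyclodeca-2,6-dien-1-one
Product: 19 (5R,6E,10S)-5-[(tert-butyldimethylsilyl)oxy]-3,7-dimethyl-10-(propan-2-yl)-3-(trimethylstannyl)cyclodec-6-en-1-one
Conditions: Me3SnLi (from Me3SnSnMe3 and MeLi), THF, −78 °C; AcOH quench
Reagents that add atoms: trimethylstannyllithium, [Li][Sn](C)(C)C
Why: Conjugate addition of the stannyl anion to the β,β-disubstituted enone (1,4-stannylation) is fast and irreversible at low temperature, removes the (Z)-olefin, and leaves C6 untouched because the enolate formed lies toward C4.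

**Step 11**
Reactants: 19 (5R,6E,10S)-5-[(tert-butyldimethylsilyl)oxy]-3,7-dimethyl-10-(propan-2-yl)-3-(trimethylstannyl)cyclodec-6-en-1-one
Product: 20 (2E,5R,6E,10S)-5-[(tert-butyldimethylsilyl)oxy]-3,7-dimethyl-10-(propan-2-yl)cyclodeca-2,6-dien-1-one
Conditions: CrO3·2C5H5N (from CrO3 and pyridine), CH2Cl2, 0 → 25 °C
Reagents that add atoms: none
Why: Oxidative destannylation of the β-stannyl ketone by the hexavalent chromium–pyridine complex regenerates the enone, and elimination from the ring conformer with C2 and C5 anti should give the (E)-olefin, so that stannylation and destannylation together invert the ring-derived (Z)-enone.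

**Step 12**
Reactants: 20 (2E,5R,6E,10S)-5-[(tert-butyldimethylsilyl)oxy]-3,7-dimethyl-10-(propan-2-yl)cyclodeca-2,6-dien-1-one
Product: 21 (1R,2E,5R,6E,10S)-5-[(tert-butyldimethylsilyl)oxy]-3,7-dimethyl-10-(propan-2-yl)cyclodeca-2,6-dien-1-ol
Conditions: i-Bu2AlH, toluene, −78 °C; aq. potassium sodium tartrate
Reagents that add atoms: none
Why: 1,2-Reduction of the twisted β,β-disubstituted enone by the bulky aluminium hydride on the carbonyl face anti to the neighbouring isopropyl group (cyclic Felkin-type attack) should give the C5 alcohol cis to the isopropyl group.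

**Step 13**
Reactants: 21 (1R,2E,5R,6E,10S)-5-[(tert-butyldimethylsilyl)oxy]-3,7-dimethyl-10-(propan-2-yl)cyclodeca-2,6-dien-1-ol
Product: 22 (1R,2E,5R,6E,10S)-5-[(tert-butyldimethylsilyl)oxy]-3,7-dimethyl-10-(propan-2-yl)cyclodeca-2,6-dien-1-yl acetate
Conditions: Ac2O, DMAP (cat.), pyridine, CH2Cl2, 0 → 25 °C
Reagents that add atoms: acetic anhydride, CC(=O)OC(C)=O
Why: DMAP-catalysed acetylation of the secondary allylic alcohol places the acetate on C5 while C1 is still silylated, so the two oxygens are told apart without any selectivity question.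

**Step 14**
Reactants: 22 (1R,2E,5R,6E,10S)-5-[(tert-butyldimethylsilyl)oxy]-3,7-dimethyl-10-(propan-2-yl)cyclodeca-2,6-dien-1-yl acetate
Product: 23 (1R,2E,5R,6E,10S)-5-hydroxy-3,7-dimethyl-10-(propan-2-yl)cyclodeca-2,6-dien-1-yl acetate
Conditions: Bu4NF, AcOH, THF, 0 → 25 °C
Reagents that add atoms: none
Why: Fluoride cleavage of the silyl ether, buffered with acetic acid so that the acetate and the acid- and base-sensitive cyclodeca-1,5-diene survive.

**Step 15**
Reactants: 23 (1R,2E,5R,6E,10S)-5-hydroxy-3,7-dimethyl-10-(propan-2-yl)cyclodeca-2,6-dien-1-yl acetate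
Product: 24 the C1 alcohol of the target, that is the C3–C4:C9–C10 diepoxide bearing the C5 acetate and a free C1 hydroxyl
Conditions: mCPBA (2.4 equiv), NaHCO3, CH2Cl2, −20 → 0 °C
Reagents that add atoms: 3-chloroperoxybenzoic acid, OOC(=O)c1cccc(Cl)c1
Why: Prilezhaev epoxidation of both (E)-trisubstituted alkenes on their outer faces, where A1,3 strain with the vinylic methyl groups keeps C1–H and C5–H eclipsed with the adjacent double bonds so that the ring covers one face of each alkene and oxygen enters syn to the allylic oxygen (hydrogen-bond directed by the free C1 hydroxyl at C9=C10, conformationally controlled at C3=C4), should set C3, C4, C9 and C10 in one operation.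

**Step 16**
Reactants: 24 the C1 alcohol of the target
Product: 25 the target, the C1 angelate and C5 acetate of the C3–C4:C9–C10 diepoxide (CNP0311463.1)
Conditions: angelic acid, 2,4,6-Cl3C6H2COCl, Et3N, toluene, 25 °C; then 24, toluene, 75 °C
Reagents that add atoms: angelic acid ((Z)-2-methylbut-2-enoic acid), C/C=C(/C)C(=O)O
Why: Yamaguchi-type acylation with the preformed mixed anhydride of angelic acid, run without a nucleophilic catalyst so that the (Z)-2-methylbut-2-enoate does not isomerise to the tiglate, should esterify the only free hydroxyl.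

**Compound list**

1 | (S)-4-benzyloxazolidin-2-one | O=C1OC[C@H](Cc2ccccc2)N1 | starting material
2 | 3-methylbut-2-enoyl chloride | CC(C)=CC(=O)Cl | starting material
3 | (S)-4-benzyl-3-(3-methylbut-2-enoyl)oxazolidin-2-one | CC(C)=CC(=O)N1[C@@H](Cc2ccccc2)COC1=O | intermediate
4 | 3-methylbut-3-en-1-ol | CC(=C)CCO | starting material
5 | 3-methylbut-3-enal | CC(=C)CC=O | intermediate
6 | dibutylboron (Z)-dienolate of 3 | C=C(C)/C=C(\OB(CCCC)CCCC)N1[C@@H](Cc2ccccc2)COC1=O | intermediate (not isolated)
7 | (S)-4-benzyl-3-[(2S,3R)-3-hydroxy-5-methyl-2-(prop-1-en-2-yl)hex-5-enoyl]oxazolidin-2-one | CC(=C)C[C@@H](O)[C@H](C(C)=C)C(=O)N1[C@@H](Cc2ccccc2)COC1=O | intermediate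
8 | (2S,3R)-3-hydroxy-N-methoxy-N,5-dimethyl-2-(prop-1-en-2-yl)hex-5-enamide | CC(=C)C[C@@H](O)[C@H](C(C)=C)C(=O)N(C)OC | intermediate
9 | (2S,3R)-3-[(tert-butyldimethylsilyl)oxy]-N-methoxy-N,5-dimethyl-2-(prop-1-en-2-yl)hex-5-enamide | CC(=C)C[C@@H](O[Si](C)(C)C(C)(C)C)[C@H](C(C)=C)C(=O)N(C)OC | intermediate
10 | (4S,5R)-5-[(tert-butyldimethylsilyl)oxy]-7-methyl-4-(prop-1-en-2-yl)octa-1,7-dien-3-one | CC(=C)C[C@@H](O[Si](C)(C)C(C)(C)C)[C@H](C(C)=C)C(=O)C=C | intermediate
11 | (5R,6S)-5-[(tert-butyldimethylsilyl)oxy]-3-methyl-6-(prop-1-en-2-yl)cyclohex-2-en-1-one | C1[C@@H](O[Si](C)(C)C(C)(C)C)[C@H](C(C)=C)C(=O)C=C1C | intermediate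
12 | 2-bromo-3-methylbut-1-ene | C=C(Br)C(C)C | starting material
13 | (3-methylbut-1-en-2-yl)lithium | [Li]C(=C)C(C)C | intermediate (not isolated)
14 | dichloro(3-methylbut-1-en-2-yl)cerium | Cl[Ce](Cl)C(=C)C(C)C | intermediate (not isolated)
15 | (1R,5R,6S)-5-[(tert-butyldimethylsilyl)oxy]-3-methyl-1-(3-methylbut-1-en-2-yl)-6-(prop-1-en-2-yl)cyclohex-2-en-1-ol | C1[C@@H](O[Si](C)(C)C(C)(C)C)[C@H](C(C)=C)[C@@](O)(C(=C)C(C)C)C=C1C | intermediate
16 | potassium alkoxide of 15 | C1[C@@H](O[Si](C)(C)C(C)(C)C)[C@H](C(C)=C)[C@@]([O-])(C(=C)C(C)C)C=C1C.[K+] | intermediate (not isolated)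
17 | potassium enolate of 18 (C5=C6 enolate, C4 and C7 trans) | [K+].[O-]/C1=C(/C(C)C)\CC/C(C)=C/[C@H](O[Si](C)(C)C(C)(C)C)C/C(C)=C\1 | intermediate (not isolated)
18 | (2Z,5R,6E,10S)-5-[(tert-butyldimethylsilyl)oxy]-3,7-dimethyl-10-(propan-2-yl)cyclodeca-2,6-dien-1-one | O=C1/C=C(C)\C[C@@H](O[Si](C)(C)C(C)(C)C)/C=C(C)/CC[C@H]1C(C)C | intermediate
19 | (5R,6E,10S)-5-[(tert-butyldimethylsilyl)oxy]-3,7-dimethyl-10-(propan-2-yl)-3-(trimethylstannyl)cyclodec-6-en-1-one (C3 epimers) | O=C1CC(C)([Sn](C)(C)C)C[C@@H](O[Si](C)(C)C(C)(C)C)/C=C(C)/CC[C@H]1C(C)C | intermediate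
20 | (2E,5R,6E,10S)-5-[(tert-butyldimethylsilyl)oxy]-3,7-dimethyl-10-(propan-2-yl)cyclodeca-2,6-dien-1-one | O=C1/C=C(C)/C[C@@H](O[Si](C)(C)C(C)(C)C)/C=C(C)/CC[C@H]1C(C)C | intermediate
21 | (1R,2E,5R,6E,10S)-5-[(tert-butyldimethylsilyl)oxy]-3,7-dimethyl-10-(propan-2-yl)cyclodeca-2,6-dien-1-ol | O[C@H]1/C=C(C)/C[C@@H](O[Si](C)(C)C(C)(C)C)/C=C(C)/CC[C@H]1C(C)C | intermediate
22 | (1R,2E,5R,6E,10S)-5-[(tert-butyldimethylsilyl)oxy]-3,7-dimethyl-10-(propan-2-yl)cyclodeca-2,6-dien-1-yl acetate | CC(=O)O[C@H]1/C=C(C)/C[C@@H](O[Si](C)(C)C(C)(C)C)/C=C(C)/CC[C@H]1C(C)C | intermediate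
23 | (1R,2E,5R,6E,10S)-5-hydroxy-3,7-dimethyl-10-(propan-2-yl)cyclodeca-2,6-dien-1-yl acetate | CC(=O)O[C@H]1/C=C(C)/C[C@@H](O)/C=C(C)/CC[C@H]1C(C)C | intermediate
24 | C1 alcohol of the target (C5 acetate of the C3–C4:C9–C10 diepoxy diol) | O[C@@H]1C[C@]2(C)O[C@H]2[C@H](OC(C)=O)[C@H](C(C)C)CC[C@]2(C)O[C@@H]12 | intermediate
25 | CNP0311463.1, the C1 angelate and C5 acetate of the diepoxide | C/C=C(/C)C(=O)O[C@@H]1C[C@]2(C)O[C@H]2[C@H](OC(C)=O)[C@H](C(C)C)CC[C@]2(C)O[C@@H]12 | target

**Step count**
Total: 16 steps. Longest linear sequence: 15 steps (steps 1 and 3–16, from 1 and 2; step 2 is a one-step side branch, and 12 enters at step 8).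

**The three steps most likely to fail**

1. Step 11 (with step 10): loss of geometric control in the elimination. The tin may leave with return to the (Z)-enone, or the olefin may end up out of conjugation.

2. Step 12: poor facial selectivity of hydride addition to the twisted enone carbonyl next to the isopropyl-bearing carbon.
Fallback, setting out from 20 and coming back at 22: the reduction is run deliberately to the C5 epimer, alcohol F1 (NaBH4, CeCl3·7H2O, MeOH, or whichever hydride favours it). The center is then inverted while the acetate is installed, by a Mitsunobu reaction (PPh3, DIAD, AcOH, toluene, 0 °C), which should give acetate 22 and replaces steps 12 and 13.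

3. Step 15: incomplete facial control at the alkene next to the acetate, and acid-triggered transannular opening of the first-formed epoxide by the remaining alkene.
Fallback, setting out from 21 and coming back at 24: each epoxide is delivered by its own hydroxyl under neutral metal-alkoxide control. VO(acac)2/t-BuOOH on 21 should give the C3–C4 epoxy alcohol F2. Acetylation (Ac2O, DMAP, pyridine) gives F3 and Bu4NF/AcOH gives the C1 alcohol F4. A second VO(acac)2/t-BuOOH epoxidation, now directed by the C1 hydroxyl, should give 24.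

**Further compounds**
F1 | step 12 | (1S,2E,5R,6E,10S)-5-[(tert-butyldimethylsilyl)oxy]-3,7-dimethyl-10-(propan-2-yl)cyclodeca-2,6-dien-1-ol (C5 epimer of 21) | O[C@@H]1/C=C(C)/C[C@@H](O[Si](C)(C)C(C)(C)C)/C=C(C)/CC[C@H]1C(C)C
F2 | step 15 | C3–C4 epoxide of 21 (C5 alcohol, C1 silyl ether, C9=C10 intact) | O[C@H]1[C@@H]2O[C@@]2(C)C[C@@H](O[Si](C)(C)C(C)(C)C)/C=C(C)/CC[C@H]1C(C)C
F3 | step 15 | C5 acetate of F2 | CC(=O)O[C@H]1[C@@H]2O[C@@]2(C)C[C@@H](O[Si](C)(C)C(C)(C)C)/C=C(C)/CC[C@H]1C(C)C
F4 | step 15 | C1 alcohol from desilylation of F3 | CC(=O)O[C@H]1[C@@H]2O[C@@]2(C)C[C@@H](O)/C=C(C)/CC[C@H]1C(C)C
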